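**Retrosynthetic overview**

1. Ring numbering: C1 (gem-diprenyl carbon), C2 (C=O), C3 (isobutyryl-bearing carbon), C4 (enol carbon), C5 (S-configured carbinol carbon with OH and prenyl), C6 (C=O). The strategy rests on the C1–C6 bond of the six-membered ring, which joins the quaternary C1 to a ketone flanked by the fully substituted C5 and is the most crowded bond of the ring.
2. Target ⇐ its C5 silyl ether ⇐ Claisen (Dieckmann) closure C3–C4 of an open-chain 3,5,7-triketo ester; the six-membered ring is the only ring of the target and is closed last.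
3. Triketo ester ⇐ retro-aldol opening (C6–C3 cleaved) of a 2-acyl-3-siloxycyclobutanone ⇐ C3 isobutyrylation of the 3-siloxycyclobutanone ⇐ [2+2] cycloaddition of diprenylketene (C1=C2) with an enantiopure 2-siloxyalkene (C3=C6), which makes C1–C6 and C2–C3; this four-membered ring is formed first and is only temporary.
4. Siloxyalkene ⇐ methyl acetoacetate (prenylation, catalytic enantioselective α-hydroxylation that sets C5, two silylations); diprenylketene ⇐ diethyl malonate and prenyl bromide via diprenylacetyl chloride.

Key step: step 10

Remark (design): a 2,2-dialkyl-3-oxycyclobutanone is expected to open at its more substituted ring bond, here C6–C1, which would undo the key bond; the isobutyryl group that C3 needs anyway is therefore placed on the cyclobutanone before ring opening, so that C3 becomes a β-diketone carbon and cleavage is directed to C6–C3, and the opening is run as a separate operation (step 12).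

Remark (assumption): the sense of induction of the titanium TADDOLate with this substrate is assumed; the ligand enantiomer that gives the R alcohol is fixed by a pilot run with assignment of configuration, both ligand enantiomers being available.

**Route**

Step 1
Reactants: 1 methyl acetoacetate; 2 prenyl bromide (1-bromo-3-methylbut-2-ene)
Product: 3 methyl 2-acetyl-5-methylhex-4-enoate (racemic)
Conditions: NaH (1.0 equiv), THF, 0 °C; 2 (0.9 equiv), 0 °C → rt
Reagents that add atoms: none
Why: C-alkylation of the sodium enolate of a β-keto ester with an allylic bromide (acetoacetic ester alkylation), the keto ester being in slight excess to suppress dialkylation; the new centre is racemic and is overwritten in step 2.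

Step 2
Reactants: 3 methyl 2-acetyl-5-methylhex-4-enoate
Product: 4 methyl (2R)-2-acetyl-2-hydroxy-5-methylhex-4-enoate
Conditions: TiCl2(TADDOLato)(MeCN)2 (5 mol%, tetra-1-naphthyl TADDOL, enantiomer that gives R), 3-(4-nitrophenyl)-2-(phenylsulfonyl)oxaziridine (1.2 equiv), CH2Cl2, rt
Reagents that add atoms: 3-(4-nitrophenyl)-2-(phenylsulfonyl)oxaziridine, O=S(=O)(c1ccccc1)N1OC1c1ccc(cc1)[N+](=O)[O-]
Why: Lewis-acid-catalysed enantioselective α-hydroxylation of a 2-alkyl β-keto ester, in which the chiral complex of tetravalent titanium holds the substrate as a two-point chelated enolate and shields one face, so that oxygen transfer from the N-sulfonyloxaziridine sets the quaternary carbinol centre (the later C5) as R, while the trisubstituted alkene is not attacked by this oxidant at room temperature.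

Step 3
Reactants: 4 methyl (2R)-2-acetyl-2-hydroxy-5-methylhex-4-enoate
Product: 5 methyl (2R)-2-acetyl-2-(tert-butyldimethylsilyloxy)-5-methylhex-4-enoate
Conditions: TBSOTf (1.3 equiv), 2,6-lutidine (2 equiv), CH2Cl2, −78 → 0 °C
Reagents that add atoms: tert-butyldimethylsilyl trifluoromethanesulfonate, CC(C)(C)[Si](C)(C)OS(=O)(=O)C(F)(F)F
Why: O-silylation of a hindered tertiary alcohol with a silyl triflate and a hindered pyridine base; the stereocentre carries no hydrogen and cannot epimerise.

Step 4
Reactants: 5 methyl (2R)-2-acetyl-2-(tert-butyldimethylsilyloxy)-5-methylhex-4-enoate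
Product: 6 methyl (2R)-2-(tert-butyldimethylsilyloxy)-5-methyl-2-[1-(trimethylsilyloxy)ethenyl]hex-4-enoate
Conditions: TMSOTf (1.2 equiv), Et3N (1.5 equiv), CH2Cl2, 0 °C; pentane, filtration, no aqueous work-up
Reagents that add atoms: trimethylsilyl trifluoromethanesulfonate, C[Si](C)(C)OS(=O)(=O)C(F)(F)F
Why: soft enolisation and O-silylation of a methyl ketone (silyl enol ether formation); the acetyl CH3 is the only enolisable position, so only the terminal 2-siloxyalkene can form.

Step 5
Reactants: 7 diethyl malonate; 2 prenyl bromide
Product: 8 diethyl 2,2-bis(3-methylbut-2-enyl)propanedioate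
Conditions: NaH (2.2 equiv), THF/DMF, 0 °C; 2 (2.3 equiv), 0 °C → rt
Reagents that add atoms: none
Why: double C-alkylation of the malonate enolate with a reactive allylic bromide (malonic ester synthesis).

Step 6
Reactants: 8 diethyl 2,2-bis(3-methylbut-2-enyl)propanedioate
Product: 9 2,2-bis(3-methylbut-2-enyl)propanedioic acid
Conditions: KOH (4 equiv), EtOH/H2O, reflux; then 1 M HCl, 0 °C
Reagents that add atoms: potassium hydroxide, [K+].[OH-]
Why: saponification of a dialkylmalonate, followed by cold, brief acidification that leaves the trisubstituted alkenes intact.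

Step 7
Reactants: 9 2,2-bis(3-methylbut-2-enyl)propanedioic acid
Product: 10 5-methyl-2-(3-methylbut-2-enyl)hex-4-enoic acid
Conditions: Cu2O (5 mol%), MeCN, reflux
Reagents that add atoms: none
Why: decarboxylation of a disubstituted malonic acid, catalysed by monovalent copper at about 80 °C so that acid-induced lactonisation onto the prenyl groups, a risk of a neat melt, is avoided.

Step 8
Reactants: 10 5-methyl-2-(3-methylbut-2-enyl)hex-4-enoic acid
Product: 11 5-methyl-2-(3-methylbut-2-enyl)hex-4-enoyl chloride
Conditions: (COCl)2 (1.3 equiv), DMF (cat.), CH2Cl2, 0 °C → rt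
Reagents that add atoms: oxalyl chloride, ClC(=O)C(=O)Cl
Why: acid chloride formation through the Vilsmeier-type chloroiminium intermediate at low temperature, with HCl leaving as a gas before it can add to the alkenes.

Step 9
Reactants: 11 5-methyl-2-(3-methylbut-2-enyl)hex-4-enoyl chloride
Product: 12 5-methyl-2-(3-methylbut-2-enyl)hexa-1,4-dien-1-one (diprenylketene)
Conditions: Et3N (1.5 equiv), toluene, 60 °C; filtration under Ar, concentration, used at once
Reagents that add atoms: none
Why: dehydrochlorination of an α,α-dialkyl acid chloride by a tertiary amine gives the disubstituted ketene, whose two CH2-branched substituents slow dimerisation enough for it to be handled as a salt-free solution.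

Step 10
Reactants: 12 diprenylketene; 6 methyl (2R)-2-(tert-butyldimethylsilyloxy)-5-methyl-2-[1-(trimethylsilyloxy)ethenyl]hex-4-enoate
Product: 13 methyl (2R)-2-(tert-butyldimethylsilyloxy)-2-[2,2-bis(3-methylbut-2-enyl)-3-oxo-1-(trimethylsilyloxy)cyclobutyl]-5-methylhex-4-enoate (both epimers at the ring carbinol carbon)
Conditions: 12 (3 equiv), MeCN (2 M in 6), 60 °C, sealed tube, Ar
Reagents that add atoms: none
Why: Proposed new method: the CH2 terminus of the siloxyalkene (C3) should add to the central, electrophilic carbon of the ketene (C2), and the resulting siloxycarbenium–enolate ion pair should collapse by attack of the enolate carbon C1 on C6, a 4-exo closure that makes the crowded C1–C6 bond inside an ion pair and so closes the cyclobutanone ring in a stepwise, formally [2+2] manner. The closest known reactions are the thermal cycloadditions of dichloroketene and diphenylketene with silyl enol ethers and of dimethylketene with alkyl enol ethers, all of which give 3-oxycyclobutanones, whereas a dialkylketene has not been joined to an α-quaternary 2-siloxyalkene; a polar solvent, high concentration and an excess of 12 are therefore used to favour the dipolar transition state over ketene dimerisation. The ring carbon C6 becomes a stereocentre for the time being; it is not controlled and need not be, since both epimers give the same ketone when the ring is opened, and C5 is not involved. The step needs regioselectivity, which the matched polarity of the two partners fixes (C3 to C2, C6 to C1), and chemoselectivity for the siloxyalkene over the three trisubstituted prenyl alkenes, which its much higher nucleophilicity secures. No Lewis acid is added, because a halide Lewis acid would strip the silyl group from the ion pair (Mukaiyama-type C-acylation without a C1–C6 bond) and would reopen the product at its more substituted bond.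

Step 11
Reactants: 14 2-methylpropanoyl chloride (isobutyryl chloride); 15 1H-benzotriazole
Product: 16 1-(benzotriazol-1-yl)-2-methylpropan-1-one
Conditions: Et3N (1.1 equiv), CH2Cl2, 0 °C → rt
Reagents that add atoms: none
Why: N-acylation of benzotriazole by an acid chloride gives a neutral, storable acyl donor that acylates ketone enolates on carbon.

Step 12
Reactants: 13 siloxycyclobutanone; 16 1-(benzotriazol-1-yl)-2-methylpropan-1-one
Product: 19 methyl (2R)-2-(tert-butyldimethylsilyloxy)-8-methyl-2,4,4-tris(3-methylbut-2-enyl)-3,5,7-trioxononanoate, via C3-isobutyryl siloxycyclobutanone 17 (not isolated), via C3-isobutyryl hydroxycyclobutanone 18 (not isolated)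
Conditions: LiN(SiMe3)2 (1.05 equiv), THF, −78 °C; 16 (1.2 equiv); LiN(SiMe3)2 (1.0 equiv), −78 → −40 °C; AcOH; Et3N·3HF (3 equiv), 0 °C → rt
Reagents that add atoms: none
Why: only C3 can be deprotonated (C1 is quaternary) and its lithium enolate is C-acylated by the N-acylbenzotriazole (enolate acylation to a β-diketone), after which mildly acidic fluoride removes only the tertiary trimethylsilyl ether and the free 2-acylcyclobutanol fragments by the retro-aldol step of the De Mayo reaction, breaking C6–C3 because C3 is now a β-diketone carbon whose exocyclic acyl group can overlap with that bond, whereas cleavage of C6–C1 would release only a simple enolate.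

Step 13
Reactants: 19 methyl (2R)-2-(tert-butyldimethylsilyloxy)-8-methyl-2,4,4-tris(3-methylbut-2-enyl)-3,5,7-trioxononanoate
Product: 20 (4S)-4-(tert-butyldimethylsilyloxy)-3-hydroxy-2-(2-methylpropanoyl)-4,6,6-tris(3-methylbut-2-enyl)cyclohex-2-ene-1,5-dione
Conditions: KOtBu (2.2 equiv), THF, 0 °C → rt; cold 1 M HCl work-up
Reagents that add atoms: none
Why: the potassium enolate of the β-diketone carbon C3 closes the six-membered ring on the C4 methyl ester (6-exo-trig Dieckmann-type Claisen cyclisation of a 3,5,7-triketo ester, the closure by which acylphloroglucinols arise), helped by the two quaternary chain carbons (gem-dialkyl effect) and driven by formation of the strongly acidic β-triketone, while the non-nucleophilic base spares the 1,3-diketone from retro-Claisen cleavage and the quaternary C5 cannot epimerise.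

Step 14
Reactants: 20 silyl ether of the target
Product: 21 (4S)-3,4-dihydroxy-2-(2-methylpropanoyl)-4,6,6-tris(3-methylbut-2-enyl)cyclohex-2-ene-1,5-dione (target, CNP0442339.1)
Conditions: HF·pyridine, pyridine, THF, 0 °C → rt
Reagents that add atoms: none
Why: fluoride cleavage of the tertiary silyl ether under buffered, weakly acidic conditions, chosen because the free acyloin–triketone is prone to base-induced acyloin rearrangement (ring contraction) and the prenyl groups to strong acid; no stereocentre is touched.

**Compound list**

1 | methyl acetoacetate | COC(=O)CC(C)=O | starting material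
2 | prenyl bromide (1-bromo-3-methylbut-2-ene) | CC(C)=CCBr | starting material
3 | methyl 2-acetyl-5-methylhex-4-enoate (racemic) | COC(=O)C(CC=C(C)C)C(C)=O | intermediate
4 | methyl (2R)-2-acetyl-2-hydroxy-5-methylhex-4-enoate | CC(=O)[C@](O)(CC=C(C)C)C(=O)OC | intermediate
5 | methyl (2R)-2-acetyl-2-(tert-butyldimethylsilyloxy)-5-methylhex-4-enoate | CC(=O)[C@](O[Si](C)(C)C(C)(C)C)(CC=C(C)C)C(=O)OC | intermediate
6 | methyl (2R)-2-(tert-butyldimethylsilyloxy)-5-methyl-2-[1-(trimethylsilyloxy)ethenyl]hex-4-enoate | C=C(O[Si](C)(C)C)[C@](O[Si](C)(C)C(C)(C)C)(CC=C(C)C)C(=O)OC | intermediate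
7 | diethyl malonate | CCOC(=O)CC(=O)OCC | starting material
8 | diethyl 2,2-bis(3-methylbut-2-enyl)propanedioate | CCOC(=O)C(CC=C(C)C)(CC=C(C)C)C(=O)OCC | intermediate
9 | 2,2-bis(3-methylbut-2-enyl)propanedioic acid | OC(=O)C(CC=C(C)C)(CC=C(C)C)C(O)=O | intermediate
10 | 5-methyl-2-(3-methylbut-2-enyl)hex-4-enoic acid | CC(C)=CCC(CC=C(C)C)C(O)=O | intermediate
11 | 5-methyl-2-(3-methylbut-2-enyl)hex-4-enoyl chloride | CC(C)=CCC(CC=C(C)C)C(Cl)=O | intermediate
12 | 5-methyl-2-(3-methylbut-2-enyl)hexa-1,4-dien-1-one (diprenylketene) | CC(C)=CCC(CC=C(C)C)=C=O | intermediate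
13 | methyl (2R)-2-(tert-butyldimethylsilyloxy)-2-[2,2-bis(3-methylbut-2-enyl)-3-oxo-1-(trimethylsilyloxy)cyclobutyl]-5-methylhex-4-enoate (both epimers at the ring carbinol carbon) | O=C1CC(O[Si](C)(C)C)([C@](O[Si](C)(C)C(C)(C)C)(CC=C(C)C)C(=O)OC)C1(CC=C(C)C)CC=C(C)C | intermediate
14 | 2-methylpropanoyl chloride (isobutyryl chloride) | CC(C)C(Cl)=O | starting material
15 | 1H-benzotriazole | c1ccc2[nH]nnc2c1 | starting material
16 | 1-(benzotriazol-1-yl)-2-methylpropan-1-one | CC(C)C(=O)n1nnc2ccccc12 | intermediate
17 | methyl (2R)-2-(tert-butyldimethylsilyloxy)-5-methyl-2-[2,2-bis(3-methylbut-2-enyl)-4-(2-methylpropanoyl)-3-oxo-1-(trimethylsilyloxy)cyclobutyl]hex-4-enoate (ring stereoisomers) | CC(C)C(=O)C1C(=O)C(CC=C(C)C)(CC=C(C)C)C1(O[Si](C)(C)C)[C@](O[Si](C)(C)C(C)(C)C)(CC=C(C)C)C(=O)OC | intermediate (not isolated)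
18 | methyl (2R)-2-(tert-butyldimethylsilyloxy)-2-[1-hydroxy-2,2-bis(3-methylbut-2-enyl)-4-(2-methylpropanoyl)-3-oxocyclobutyl]-5-methylhex-4-enoate (ring stereoisomers) | CC(C)C(=O)C1C(=O)C(CC=C(C)C)(CC=C(C)C)C1(O)[C@](O[Si](C)(C)C(C)(C)C)(CC=C(C)C)C(=O)OC | intermediate (not isolated)
19 | methyl (2R)-2-(tert-butyldimethylsilyloxy)-8-methyl-2,4,4-tris(3-methylbut-2-enyl)-3,5,7-trioxononanoate | CC(C)C(=O)CC(=O)C(CC=C(C)C)(CC=C(C)C)C(=O)[C@](O[Si](C)(C)C(C)(C)C)(CC=C(C)C)C(=O)OC | intermediate
20 | (4S)-4-(tert-butyldimethylsilyloxy)-3-hydroxy-2-(2-methylpropanoyl)-4,6,6-tris(3-methylbut-2-enyl)cyclohex-2-ene-1,5-dione | CC(C)=CCC1(CC=C(C)C)C(=O)C(C(=O)C(C)C)=C(O)[C@@](O[Si](C)(C)C(C)(C)C)(CC=C(C)C)C1=O | intermediate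
21 | (4S)-3,4-dihydroxy-2-(2-methylpropanoyl)-4,6,6-tris(3-methylbut-2-enyl)cyclohex-2-ene-1,5-dione | CC(C)=CCC1(CC=C(C)C)C(=O)C(C(=O)C(C)C)=C(O)[C@@](O)(CC=C(C)C)C1=O | target

**Step count and risks**

Total step count: 14. Longest linear sequence: 9 steps (steps 5, 6, 7, 8, 9, 10, 12, 13, 14, from diethyl malonate).

The three steps most likely to fail:

Step 10 (Proposed new method). Three processes may defeat it:
- the cycloaddition may not start, because a dialkylketene is a weak electrophile and C6 sits next to a quaternary carbon;
- the ion pair may collapse by silyl transfer instead of C–C bond formation;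
- the crowded adduct may revert at 60 °C while the ketene is lost to dimerisation.

The last two processes lead to the C3-acylated enol ether without the C1–C6 bond.

The fallback uses known reactions only, sets out from 3 (with 11 and 14 as acyl donors) and comes back to the route at 20. Compound 3 is hydroxylated as in step 2 but with the mirror-image titanium TADDOLate to give methyl (2S)-2-acetyl-2-hydroxy-5-methylhex-4-enoate F1. Silylation (TBSOTf, 2,6-lutidine) gives methyl (2S)-2-acetyl-2-(tert-butyldimethylsilyloxy)-5-methylhex-4-enoate F2. Soft enolisation of the acetyl group (MgBr2·OEt2, i-Pr2NEt, CH2Cl2) and C-acylation with 11 give the β-diketone methyl (2S)-2-(tert-butyldimethylsilyloxy)-9-methyl-2,6-bis(3-methylbut-2-enyl)-3,5-dioxodec-8-enoate F3. LiN(i-Pr)2 (3 equiv, THF, −78 → 0 °C) forms the 1,3-diketone dianion, whose γ-carbon (the diprenyl methine, the later C1) attacks the methyl ester in a Claisen cyclisation to give (4S)-4-(tert-butyldimethylsilyloxy)-2,2,4-tris(3-methylbut-2-enyl)cyclohexane-1,3,5-trione F4. O-Acylation with 14 and Et3N gives the enol ester (6S)-6-(tert-butyldimethylsilyloxy)-4,4,6-tris(3-methylbut-2-enyl)-3,5-dioxocyclohex-1-en-1-yl 2-methylpropanoate F5, and a DMAP-catalysed O-to-C acyl shift gives 20. In this sequence the ester carbon becomes C6 and the acetyl carbon C4, the reverse of the main route, which is why the S hydroxy ester is needed to reach the same configuration at C5.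

Step 12. The enolate of 13 may lose silanolate (β-elimination to a cyclobutenone), may be acylated on oxygen, or may not form cleanly next to the fully substituted C6.

The fallback sets out from 13 and comes back at 19. Compound 13 is opened directly with buffered fluoride (Bu4NF, AcOH, THF, 0 °C). The product methyl (2R)-2-(tert-butyldimethylsilyloxy)-2,4,4-tris(3-methylbut-2-enyl)-3,5-dioxohexanoate F6 is separated from the isomeric diketone that arises when the C6–C1 bond breaks instead. The acetyl group of F6, its only enolisable position, is then C-acylated with 14 under soft enolisation (MgBr2·OEt2, i-Pr2NEt, CH2Cl2) to give 19. This detour gives up control over the direction of ring opening and is taken only if the enolate chemistry on 13 cannot be made to work.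

Step 2. Facial selectivity may be insufficient with the small methyl ester and the acyclic substrate, which would leave 4 enantiomerically impure; the enantiomeric purity should be checked on a chiral phase at the stage of 4 or 5.

The fallback sets out from 3 and comes back at 4. The sodium enolate is hydroxylated without a chiral catalyst (NaN(SiMe3)2, THF, −78 °C; 3-phenyl-2-(phenylsulfonyl)oxaziridine) to give racemic methyl 2-acetyl-2-hydroxy-5-methylhex-4-enoate F7. The enantiomers are separated by preparative chromatography on a chiral stationary phase to give 4; the S enantiomer is compound F1 and can feed the first fallback.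

**Further compounds**

F1 | step 10 | methyl (2S)-2-acetyl-2-hydroxy-5-methylhex-4-enoate | CC(=O)[C@@](O)(CC=C(C)C)C(=O)OC
F2 | step 10 | methyl (2S)-2-acetyl-2-(tert-butyldimethylsilyloxy)-5-methylhex-4-enoate | CC(=O)[C@@](O[Si](C)(C)C(C)(C)C)(CC=C(C)C)C(=O)OC
F3 | step 10 | methyl (2S)-2-(tert-butyldimethylsilyloxy)-9-methyl-2,6-bis(3-methylbut-2-enyl)-3,5-dioxodec-8-enoate | CC(C)=CCC(CC=C(C)C)C(=O)CC(=O)[C@@](O[Si](C)(C)C(C)(C)C)(CC=C(C)C)C(=O)OC
F4 | step 10 | (4S)-4-(tert-butyldimethylsilyloxy)-2,2,4-tris(3-methylbut-2-enyl)cyclohexane-1,3,5-trione | CC(C)=CCC1(CC=C(C)C)C(=O)CC(=O)[C@@](O[Si](C)(C)C(C)(C)C)(CC=C(C)C)C1=O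
F5 | step 10 | (6S)-6-(tert-butyldimethylsilyloxy)-4,4,6-tris(3-methylbut-2-enyl)-3,5-dioxocyclohex-1-en-1-yl 2-methylpropanoate | CC(C)=CCC1(CC=C(C)C)C(=O)C=C(OC(=O)C(C)C)[C@@](O[Si](C)(C)C(C)(C)C)(CC=C(C)C)C1=O
F6 | step 12 | methyl (2R)-2-(tert-butyldimethylsilyloxy)-2,4,4-tris(3-methylbut-2-enyl)-3,5-dioxohexanoate | CC(=O)C(CC=C(C)C)(CC=C(C)C)C(=O)[C@](O[Si](C)(C)C(C)(C)C)(CC=C(C)C)C(=O)OC
F7 | step 2 | methyl 2-acetyl-2-hydroxy-5-methylhex-4-enoate, racemic | CC(=O)C(O)(CC=C(C)C)C(=O)OC
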